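## Structural features

The target is a cis-fused furo[3,2-b]pyran-5-one: a tetrahydrofuran (ring A: ring oxygen, C4, C5, C6, C7) shares its C4–C5 bond with an α,β-unsaturated δ-lactone (ring B: C1, C2=C3, C4, C5, O5). Atoms are numbered along the chain from the lactone carbonyl C1 to the methyl C12. C7 carries an (E)-C8=C9 alkene leading to C10 (free hydroxyl, S) and C11 (benzoate, R), an anti 1,2-dioxygenated pair. The four ring stereocentres C4–C7 are contiguous and all-cis: C3, O5, O6 and C8 lie on one face of ring A. Fragile points are the unsaturated lactone (conjugate addition, base-induced opening, attack by a free C8 hydroxyl that sits cis to C3), the C11 benzoate beside a free C10 hydroxyl (1,2-acyl shift under base or basic fluoride), and any aldehyde at C8 (epimerisable C7). The real difficulty is the all-cis array: an oxidant adding to a C5=C6 alkene flanked by cis substituents at C4 and C7 takes the open face and puts O5 and O6 trans to them. The key step turns this bias round: on ring A as a cis-2,5-disubstituted 2,5-dihydrofuran with a C5=C6 alkene, iodine takes the open face and two successive inversions return both oxygens to the crowded face.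

## Logic of the disconnections

26 is cut at C9–C10 into 21 and 25. This joins two fragments at a carbinol carbon and lets the C11 centre of 25 direct C10. The forward step needs an alkenyl–metal species that adds only to an aldehyde, leaves the lactone, the benzoate and a free hydroxyl alone, and prefers the 10,11-anti product; no protecting group then remains to be removed.

21 is traced through 20 to 19 by cutting C8=C9 (a one-carbon olefination) and lowering C8 to the alcohol level. This leaves a bicyclic diol with all four ring stereocentres. The forward steps need a primary-selective oxidation and a non-basic, E-selective olefination that tolerates the free O6 hydroxyl.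

25 is traced through 23 to 22: the aldehyde carbonyl comes from cleavage of a terminal alkene, and the benzoate from acylation with retention. This keeps hydride and base away from the α-acyloxy centre, which must be R.

19 is opened at the O5–C1 bond and given back its acetyl and silyl groups, then its C2=C3 alkene is raised to an alkyne: 19 to 16 to 15. This removes ring B and its base-sensitive enoate geometry. The forward steps need a Z-selective semi-reduction and an acidic solvolysis in which O5 (six-membered ring) is chosen over O6 (seven-membered ring).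

15 is cut at the C5–O and C6–O bonds to 12. Two stereocentres are removed at once, leaving a dihydrofuran with only two, 1,4-related, stereocentres. The forward step must put both oxygens on the crowded face; it does so by attack of iodine on the open face and double inversion, through 13 and 14.

12 is cut at C1–C2 to 11 and 7, and 11 is recapped with silicon to 10. The ester comes last because an ynoate would not survive an alkoxide nucleophile; a silyl-capped alkyne does. The carboxylation must not deprotonate C4.

10 is cut at C5=C6 to 9 (ring-closing metathesis). This reduces ring A to an acyclic bis-allylic ether; the forward step only has to close a five-membered ring without touching the alkyne.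

9 is cut at the O–C7 bond to 4 and 8. This separates the two stereocentres: C4 is bought by resolution, and C7 is made by a catalyst that attacks the substituted terminus of an allyl unit and chooses its face independently of C4. An (E)-configured 8 is required for reliable branched and facial selectivity.

4 goes back through 3 to 1 (silicon cap, then resolution); 8 goes back through 6 to 5 and 7 (monosilylation, then carbonate formation).

## Other disconnections considered

Alternative 1: The cut runs through C2=C3 and through the bond from C8 to its terminal methylene. The bicyclic lactone A2 is traced to the endo,endo 7-oxanorbornene A1 (acrylate on the future O5, silyl ether on O6), the desymmetrised form of a meso diol. Forward, a ruthenium alkylidene opens the strained ring alkene and the alkylidene formed at C3 closes onto the acrylate; this makes ring B and frees ring A with a vinyl group on C7.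
- In its favour: the four ring stereocentres are fixed relative to one another by the bicyclic skeleton and need no face-selective reagent; both rings appear in one catalytic step with no stoichiometric metal; O6 arrives protected.
- Against it here: the endo,endo diol series is the less accessible one; the absolute configuration rests on a single desymmetrisation; the catalyst must open the ring so that ruthenium ends on C3 and then engage an electron-poor acrylate, otherwise oligomers or the wrong diene result; the C9–C12 chain still has to be joined to a hindered C7 vinyl group by cross-metathesis.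
- Comparison: structurally A2 is closer to the target than 15, and this plan is the better one on step economy for the core. On stereocontrol at C4–C7 it is at least the equal of the chosen plan. Mechanistically its key step carries more regiochemical uncertainty than the two-inversion sequence, and its side-chain attachment is no easier than the chromium coupling.

Alternative 2: The cut is the bond from the ring oxygen to C4. The all-cis tetrahydrofuran diol A4 is traced to the open-chain cis-4,5-epoxide A3 with free C6 and C7 hydroxyls and the complete side chain. Forward, BF3·OEt2 activates the epoxide and the C7 hydroxyl attacks propargylic C4 with inversion (5-endo), which frees the C5 hydroxyl.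
- In its favour: it is convergent, with C10 and C11 in place before ring formation; every ring stereocentre is set beforehand by reagent control on an open chain; the cyclisation transfers configuration and needs no facial choice and no resolution.
- Against it here: endo opening has only an alkynyl group to favour C4; a propargylic cation would erode the inversion; the Lewis acid also meets an allylic silyl ether at C10 and a benzoate that can shift; the cis-epoxide of a Z-enyne is a hard case for asymmetric epoxidation; after the key step C1 must still be oxidised to the acid level, the alkyne semi-reduced, the lactone closed and two silyl ethers removed.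
- Comparison: on convergence, and in transferring stereochemistry in the key step where the chosen plan induces it, this plan is equal or better. On reliability of the ring-forming mode and on exposure of functional groups to a Lewis acid the chosen plan is safer. The total step count is likely comparable because A3 is long to make.

Alternative 3: The cut is O5–C1, so ring B is grown from a furan; the ring-oxygen–C4 bond follows later. The pyranone lactol A6 is traced to the C5 furyl carbinol A5, whose C6 and C7 oxygens are tied in an acetonide. Forward, singlet oxygen adds across the furan, Me2S reduces the endoperoxide, and the C5 hydroxyl closes on C1.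
- In its favour: the furan supplies C1–C4 with the right oxidation pattern; the ring expansion is dependable and neutral; the side chain is already attached.
- Against it here: singlet oxygen must choose the furan over the C8=C9 alkene with its allylic hydrogens; A6 is a sensitive enone lactol; ring A is still missing and needs acetonide removal, addition of O7 to the C4 ketone and reduction of the bicyclic ketal from the convex face, where conjugate reduction and allylic transposition compete; C4 is set only at that late stage; the lactol must still be oxidised.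
- Comparison: the key step itself is at least as dependable as the Woodward step, and the plan is the better one on convergence. The chosen plan is stronger on the definition of C4 and has fewer delicate operations after the key step. Step economy is similar or slightly worse.

Key step: step 9

Remark (C11): C11 of the target is R; a 2-acyloxypropanal made from an (S)-lactate with retention would give the C11 epimer, so the aldehyde is built in the R series from (R)-but-3-en-2-ol.
Remark (carbonate geometry): the allyl carbonate is used as the (E) isomer, from (E)-but-2-ene-1,4-diol, because branched and facial selectivity in iridium allyl chemistry is reliable for (E) substrates and lower for (Z) ones.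
Remark (supply): (E)-but-2-ene-1,4-diol and (R)-but-3-en-2-ol are assumed to be catalogue compounds.
Remark (ligand sense): the (Ra,R,R) phosphoramidite is assigned by analogy with oxygen and nitrogen nucleophiles on other (E)-carbonates; should it give the 4,7-trans ether, its mirror image is used and nothing else changes.
Remark (15): 15 is written as the O6 acetate; its O5-acetyl regioisomer may accompany it and is carried along, since step 11 removes the acetyl group from either oxygen.

## Steps

Step 1
Reactants: 1 rac-pent-1-en-4-yn-3-ol
Product: 3 rac-5-(trimethylsilyl)pent-1-en-4-yn-3-ol, via bis-silyl ether 2 (not isolated)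
Conditions: EtMgBr (2.2 equiv), THF, 0 °C to rt; TMSCl (2.2 equiv), 0 °C; 1 M aq. HCl, rt
Reagents that add atoms: chlorotrimethylsilane, C[Si](C)(C)Cl
Why: The Grignard reagent removes the hydroxyl and the acetylenic protons and both sites are silylated to 2; dilute acid hydrolyses the O–Si bond while the alkynyl C–Si bond stays (standard C-silylation of a propargylic alcohol).

Step 2
Reactants: 3 rac-5-(trimethylsilyl)pent-1-en-4-yn-3-ol
Product: 4 (3S)-5-(trimethylsilyl)pent-1-en-4-yn-3-ol
Conditions: Pseudomonas fluorescens lipase, vinyl acetate (3 equiv), hexane, 30 °C, stopped just past half conversion; chromatography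
Reagents that add atoms: none
Why: Lipase-catalysed kinetic resolution by irreversible acyl transfer; by the empirical size rule for secondary alcohols (silylethynyl large, vinyl medium) the R enantiomer should be acetylated and the S alcohol 4, which carries the C4 configuration of the target, recovered.

Step 3
Reactants: 5 (2E)-but-2-ene-1,4-diol
Product: 6 (2E)-4-[(tert-butyldiphenylsilyl)oxy]but-2-en-1-ol
Conditions: NaH (1.0 equiv), THF, 0 °C; TBDPSCl (1.0 equiv), rt
Reagents that add atoms: tert-butyl(chloro)diphenylsilane, CC(C)(C)[Si](Cl)(c1ccccc1)c1ccccc1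
Why: Monosilylation of a symmetrical diol through its sparingly soluble monosodium alkoxide; one equivalent each of base and silyl chloride keeps the bis-ether low.

Step 4
Reactants: 6 (2E)-4-[(tert-butyldiphenylsilyl)oxy]but-2-en-1-ol; 7 methyl chloroformate
Product: 8 (2E)-4-[(tert-butyldiphenylsilyl)oxy]but-2-en-1-yl methyl carbonate
Conditions: pyridine, CH2Cl2, 0 °C
Reagents that add atoms: none
Why: Acylation of the primary allylic alcohol by the chloroformate; the (E)-methyl carbonate is the usual leaving group for iridium allyl chemistry and releases CO2 and methoxide on ionisation.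

Step 5
Reactants: 4 (3S)-5-(trimethylsilyl)pent-1-en-4-yn-3-ol; 8 (2E)-4-[(tert-butyldiphenylsilyl)oxy]but-2-en-1-yl methyl carbonate
Product: 9 tert-butyldiphenyl{[(2R)-2-{[(3S)-5-(trimethylsilyl)pent-1-en-4-yn-3-yl]oxy}but-3-en-1-yl]oxy}silane
Conditions: 4, Et2Zn (0.5 equiv), THF, 0 °C; then 8 (1.2 equiv), [Ir(cod)Cl]2 (2.5 mol%), (11bR)-N,N-bis[(1R)-1-phenylethyl]dinaphtho[2,1-d:1',2'-f][1,3,2]dioxaphosphepin-4-amine (5 mol%, catalyst pre-activated with n-PrNH2), THF, rt
Reagents that add atoms: none
Why: Iridium-catalysed allylic etherification with a zinc alkoxide: the (E)-carbonate ionises to a π-allyl complex of the cyclometalated iridium phosphoramidite and the oxygen of 4 attacks the substituted terminus (branched ether). The new C7 centre (R) is set by the ligand and not by the remote C4 centre, which is carried unchanged.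

Step 6
Reactants: 9 tert-butyldiphenyl{[(2R)-2-{[(3S)-5-(trimethylsilyl)pent-1-en-4-yn-3-yl]oxy}but-3-en-1-yl]oxy}silane
Product: 10 tert-butyldiphenyl{[(2R,5S)-5-[(trimethylsilyl)ethynyl]-2,5-dihydrofuran-2-yl]methoxy}silane (cis)
Conditions: second-generation Grubbs catalyst RuCl2(=CHPh)(H2IMes)(PCy3) (3 mol%), CH2Cl2, 40 °C
Reagents that add atoms: none
Why: Ring-closing metathesis of the two terminal vinyl groups closes the five-membered ring with loss of ethene; the silyl-capped alkyne is too hindered for enyne metathesis and neither stereocentre is touched, so the 2,5-cis relationship follows from step 5.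

Step 7
Reactants: 10 tert-butyldiphenyl{[(2R,5S)-5-[(trimethylsilyl)ethynyl]-2,5-dihydrofuran-2-yl]methoxy}silane
Product: 11 tert-butyl{[(2R,5S)-5-ethynyl-2,5-dihydrofuran-2-yl]methoxy}diphenylsilane (cis)
Conditions: K2CO3 (0.3 equiv), MeOH, 0 °C to rt
Reagents that add atoms: none
Why: Methanolysis of the alkynyl C–Si bond by catalytic methoxide; the primary TBDPS ether and the ring are inert to K2CO3 in MeOH.

Step 8
Reactants: 11 tert-butyl{[(2R,5S)-5-ethynyl-2,5-dihydrofuran-2-yl]methoxy}diphenylsilane; 7 methyl chloroformate
Product: 12 methyl 3-[(2S,5R)-5-{[(tert-butyldiphenylsilyl)oxy]methyl}-2,5-dihydrofuran-2-yl]prop-2-ynoate (cis)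
Conditions: n-BuLi (1.0 equiv), THF, −78 °C; cannulated into 7 (3 equiv), THF, −78 °C; AcOH quench at −78 °C
Reagents that add atoms: none
Why: Acylation of the lithium acetylide by the chloroformate; inverse addition at −78 °C, no excess base and a cold acidic quench protect the now acidic C4–H (propargylic to an ynoate, allylic and α to oxygen) from allene formation or epimerisation.

Step 9
Reactants: 12 methyl 3-[(2S,5R)-5-{[(tert-butyldiphenylsilyl)oxy]methyl}-2,5-dihydrofuran-2-yl]prop-2-ynoate
Product: 15 methyl 3-[(2R,3S,4S,5S)-4-acetoxy-5-{[(tert-butyldiphenylsilyl)oxy]methyl}-3-hydroxyoxolan-2-yl]prop-2-ynoate (all-cis), via iodo acetate 13 (not isolated), via acetoxonium ion 14 (not isolated)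
Conditions: AgOAc (2.3 equiv), I2 (1.1 equiv), AcOH, rt, dark; then H2O (3 equiv) in AcOH, 60–80 °C
Reagents that add atoms: silver acetate, CC(=O)[O-].[Ag+]; water, O
Why: Woodward cis-hydroxylation, the wet variant of the Prévost reaction. Acetyl hypoiodite from I2 and AgOAc delivers iodine to C5=C6 on the face turned away from the C4 and C7 substituents, and acetate opens the iodonium ion anti, which gives 13 with its oxygen on the substituent face. AgOAc then removes iodide while the acetate carbonyl attacks the same carbon from behind (5-exo-tet displacement with inversion), so the cis-fused 1,3-dioxolan-2-ylium ion 14 lies wholly on the substituent face. Water adds to the cationic carbon and the ortho acid collapses to the cis hydroxy acetate, so no ring remains closed in 15. C5 and C6 are both set by the substrate: one by anti opening and the other by inversion, the face of iodine attack being fixed by the two cis substituents. The step needs face selectivity only; which carbon acetate enters first and which oxygen keeps the acetyl group is immaterial, because both hydroxy acetates converge in step 11. Chemoselectivity rests on the ynoate, which is too electron-poor to form an iodonium ion and too linear to lactonise, and on the TBDPS ether, which should tolerate warm aqueous AcOH and offers no participating carbonyl.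

Step 10
Reactants: 15 methyl 3-[(2R,3S,4S,5S)-4-acetoxy-5-{[(tert-butyldiphenylsilyl)oxy]methyl}-3-hydroxyoxolan-2-yl]prop-2-ynoate
Product: 16 methyl (2Z)-3-[(2R,3S,4S,5S)-4-acetoxy-5-{[(tert-butyldiphenylsilyl)oxy]methyl}-3-hydroxyoxolan-2-yl]prop-2-enoate
Conditions: H2 (1 atm), Pd/CaCO3 poisoned with Pb(OAc)2 (Lindlar catalyst), quinoline, EtOAc, rt
Reagents that add atoms: none
Why: Syn semi-hydrogenation of the alkyne on poisoned palladium gives the (Z)-enoate, the only geometry that lets C1 reach O5; quinoline limits over-reduction, and partial closure to 17 at this stage is harmless.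

Step 11
Reactants: 16 methyl (2Z)-3-[(2R,3S,4S,5S)-4-acetoxy-5-{[(tert-butyldiphenylsilyl)oxy]methyl}-3-hydroxyoxolan-2-yl]prop-2-enoate
Product: 19 (2S,3R,3aR,7aR)-3-hydroxy-2-(hydroxymethyl)-2,3,3a,7a-tetrahydro-5H-furo[3,2-b]pyran-5-one, via acetoxy lactone 17 (not isolated), via silyl ether lactone 18 (not isolated)
Conditions: AcCl (5 equiv), MeOH, 0 °C to rt; evaporation with toluene; trituration with hexane
Reagents that add atoms: none
Why: Methanolic HCl from AcCl should do three things in one flask: the Z-δ-hydroxy enoate lactonises on O5 (O6 would need a seven-membered ring), the acetate is removed by acid-catalysed transesterification from whichever oxygen holds it, and the primary TBDPS ether is solvolysed. Acid is chosen because base would open or add to the unsaturated lactone; the by-products are volatile or hexane-soluble, so the polar diol needs no aqueous work-up.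

Step 12
Reactants: 19 (2S,3R,3aR,7aR)-3-hydroxy-2-(hydroxymethyl)-2,3,3a,7a-tetrahydro-5H-furo[3,2-b]pyran-5-one
Product: 20 (2R,3S,3aR,7aR)-3-hydroxy-5-oxo-2,3,3a,7a-tetrahydro-5H-furo[3,2-b]pyran-2-carbaldehyde
Conditions: TEMPO (0.2 equiv), PhI(OAc)2 (1.2 equiv), CH2Cl2–MeCN, rt; used at once
Reagents that add atoms: none
Why: Oxoammonium oxidation (TEMPO/PhI(OAc)2) is selective for the primary alcohol of a 1,3-diol and stops at the β-hydroxy aldehyde because no lactol can form; the weakly acidic medium spares the lactone and the C7 centre.

Step 13
Reactants: 20 (2R,3S,3aR,7aR)-3-hydroxy-5-oxo-2,3,3a,7a-tetrahydro-5H-furo[3,2-b]pyran-2-carbaldehyde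
Product: 21 (2S,3R,3aR,7aR)-3-hydroxy-2-[(E)-2-iodoethenyl]-2,3,3a,7a-tetrahydro-5H-furo[3,2-b]pyran-5-one
Conditions: CrCl2 (8 equiv), CHI3 (3 equiv), THF–1,4-dioxane (1:6), 0 °C to rt, dark
Reagents that add atoms: iodoform, IC(I)I
Why: Takai iodo-olefination: the geminal dichromium species from CHI3 and divalent chromium adds to the aldehyde and eliminates to the (E)-vinyl iodide; the reagent is non-basic and tolerates free hydroxyl groups and unsaturated lactones.

Step 14
Reactants: 22 (2R)-but-3-en-2-ol
Product: 23 (2R)-but-3-en-2-yl benzoate
Conditions: BzCl (1.2 equiv), pyridine, DMAP (cat.), CH2Cl2, 0 °C to rt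
Reagents that add atoms: benzoyl chloride, O=C(Cl)c1ccccc1
Why: Acylation of the secondary alcohol with retention (the C–O bond is not touched); this installs the C11 benzoate of the target in the R configuration.

Step 15
Reactants: 23 (2R)-but-3-en-2-yl benzoate
Product: 25 (2R)-1-oxopropan-2-yl benzoate, via ozonide 24 (not isolated)
Conditions: O3, CH2Cl2, −78 °C; Me2S, −78 °C to rt; used freshly
Reagents that add atoms: ozone, [O-][O+]=O
Why: Ozonolysis with reductive work-up cleaves the terminal alkene to the aldehyde under neutral conditions, with no hydride or base that could attack or shift the benzoate or racemise the α-acyloxy aldehyde.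

Step 16
Reactants: 21 (2S,3R,3aR,7aR)-3-hydroxy-2-[(E)-2-iodoethenyl]-2,3,3a,7a-tetrahydro-5H-furo[3,2-b]pyran-5-one; 25 (2R)-1-oxopropan-2-yl benzoate
Product: 26 (2R,3S,4E)-3-hydroxy-5-[(2S,3R,3aR,7aR)-3-hydroxy-5-oxo-2,3,3a,7a-tetrahydro-5H-furo[3,2-b]pyran-2-yl]pent-4-en-2-yl benzoate (the target)
Conditions: 25 (3 equiv), CrCl2 (6 equiv), NiCl2 (2 mol%), DMSO, rt; aqueous potassium sodium tartrate work-up
Reagents that add atoms: none
Why: Nozaki–Hiyama–Kishi coupling: zerovalent nickel inserts into the C–I bond and transmetalation gives an alkenyl species of trivalent chromium that adds only to the aldehyde, with the E geometry retained and the lactone, benzoate and hydroxyls tolerated. C10 is set by Felkin–Anh addition anti to the C11–OBz bond, which should favour the 10,11-anti (10S,11R) isomer; neutral work-up avoids benzoate migration and the product needs no deprotection.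

## Compound list

1 | rac-pent-1-en-4-yn-3-ol | C=CC(O)C#C | starting material
2 | rac-trimethyl{[5-(trimethylsilyl)pent-1-en-4-yn-3-yl]oxy}silane | C=CC(O[Si](C)(C)C)C#C[Si](C)(C)C | intermediate
3 | rac-5-(trimethylsilyl)pent-1-en-4-yn-3-ol | C=CC(O)C#C[Si](C)(C)C | intermediate
4 | (3S)-5-(trimethylsilyl)pent-1-en-4-yn-3-ol | C=C[C@H](O)C#C[Si](C)(C)C | intermediate
5 | (2E)-but-2-ene-1,4-diol | OC/C=C/CO | starting material
6 | (2E)-4-[(tert-butyldiphenylsilyl)oxy]but-2-en-1-ol | OC/C=C/CO[Si](c1ccccc1)(c1ccccc1)C(C)(C)C | intermediate
7 | methyl chloroformate | COC(=O)Cl | starting material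
8 | (2E)-4-[(tert-butyldiphenylsilyl)oxy]but-2-en-1-yl methyl carbonate | COC(=O)OC/C=C/CO[Si](c1ccccc1)(c1ccccc1)C(C)(C)C | intermediate
9 | tert-butyldiphenyl{[(2R)-2-{[(3S)-5-(trimethylsilyl)pent-1-en-4-yn-3-yl]oxy}but-3-en-1-yl]oxy}silane | C=C[C@@H](C#C[Si](C)(C)C)O[C@H](C=C)CO[Si](c1ccccc1)(c1ccccc1)C(C)(C)C | intermediate
10 | tert-butyldiphenyl{[(2R,5S)-5-[(trimethylsilyl)ethynyl]-2,5-dihydrofuran-2-yl]methoxy}silane | C[Si](C)(C)C#C[C@@H]1C=C[C@H](CO[Si](c2ccccc2)(c2ccccc2)C(C)(C)C)O1 | intermediate
11 | tert-butyl{[(2R,5S)-5-ethynyl-2,5-dihydrofuran-2-yl]methoxy}diphenylsilane | C#C[C@@H]1C=C[C@H](CO[Si](c2ccccc2)(c2ccccc2)C(C)(C)C)O1 | intermediate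
12 | methyl 3-[(2S,5R)-5-{[(tert-butyldiphenylsilyl)oxy]methyl}-2,5-dihydrofuran-2-yl]prop-2-ynoate | COC(=O)C#C[C@@H]1C=C[C@H](CO[Si](c2ccccc2)(c2ccccc2)C(C)(C)C)O1 | intermediate
13 | methyl 3-[(2R,3R,4R,5S)-4-acetoxy-5-{[(tert-butyldiphenylsilyl)oxy]methyl}-3-iodooxolan-2-yl]prop-2-ynoate (iodine trans to the C4 and C7 substituents, acetate cis) | COC(=O)C#C[C@H]1O[C@@H](CO[Si](c2ccccc2)(c2ccccc2)C(C)(C)C)[C@@H](OC(C)=O)[C@@H]1I | intermediate
14 | acetoxonium ion: 2-methyl-1,3-dioxolan-2-ylium cis-fused across C5/C6 on the face of the C4 and C7 substituents, acetate counter-ion | COC(=O)C#C[C@H]1O[C@@H](CO[Si](c2ccccc2)(c2ccccc2)C(C)(C)C)[C@@H]3[C@H]1[O+]=C(C)O3.CC(=O)[O-] | intermediate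
15 | methyl 3-[(2R,3S,4S,5S)-4-acetoxy-5-{[(tert-butyldiphenylsilyl)oxy]methyl}-3-hydroxyoxolan-2-yl]prop-2-ynoate | COC(=O)C#C[C@H]1O[C@@H](CO[Si](c2ccccc2)(c2ccccc2)C(C)(C)C)[C@@H](OC(C)=O)[C@H]1O | intermediate
16 | methyl (2Z)-3-[(2R,3S,4S,5S)-4-acetoxy-5-{[(tert-butyldiphenylsilyl)oxy]methyl}-3-hydroxyoxolan-2-yl]prop-2-enoate | COC(=O)/C=C\[C@H]1O[C@@H](CO[Si](c2ccccc2)(c2ccccc2)C(C)(C)C)[C@@H](OC(C)=O)[C@H]1O | intermediate
17 | (2S,3R,3aS,7aR)-2-{[(tert-butyldiphenylsilyl)oxy]methyl}-5-oxo-2,3,3a,7a-tetrahydro-5H-furo[3,2-b]pyran-3-yl acetate | CC(C)(C)[Si](c1ccccc1)(c1ccccc1)OC[C@@H]1O[C@@H]2C=CC(=O)O[C@@H]2[C@@H]1OC(C)=O | intermediate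
18 | (2S,3R,3aR,7aR)-2-{[(tert-butyldiphenylsilyl)oxy]methyl}-3-hydroxy-2,3,3a,7a-tetrahydro-5H-furo[3,2-b]pyran-5-one | CC(C)(C)[Si](c1ccccc1)(c1ccccc1)OC[C@@H]1O[C@@H]2C=CC(=O)O[C@@H]2[C@@H]1O | intermediate
19 | (2S,3R,3aR,7aR)-3-hydroxy-2-(hydroxymethyl)-2,3,3a,7a-tetrahydro-5H-furo[3,2-b]pyran-5-one | OC[C@@H]1O[C@@H]2C=CC(=O)O[C@@H]2[C@@H]1O | intermediate
20 | (2R,3S,3aR,7aR)-3-hydroxy-5-oxo-2,3,3a,7a-tetrahydro-5H-furo[3,2-b]pyran-2-carbaldehyde | O=C[C@@H]1O[C@@H]2C=CC(=O)O[C@@H]2[C@@H]1O | intermediate
21 | (2S,3R,3aR,7aR)-3-hydroxy-2-[(E)-2-iodoethenyl]-2,3,3a,7a-tetrahydro-5H-furo[3,2-b]pyran-5-one | I/C=C/[C@@H]1O[C@@H]2C=CC(=O)O[C@@H]2[C@@H]1O | intermediate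
22 | (2R)-but-3-en-2-ol | C[C@@H](O)C=C | starting material
23 | (2R)-but-3-en-2-yl benzoate | C[C@@H](OC(=O)c1ccccc1)C=C | intermediate
24 | (1R)-1-(1,2,4-trioxolan-3-yl)ethyl benzoate (mixture at the ring carbon) | C[C@@H](OC(=O)c1ccccc1)C1OCOO1 | intermediate
25 | (2R)-1-oxopropan-2-yl benzoate | C[C@@H](OC(=O)c1ccccc1)C=O | intermediate
26 | (2R,3S,4E)-3-hydroxy-5-[(2S,3R,3aR,7aR)-3-hydroxy-5-oxo-2,3,3a,7a-tetrahydro-5H-furo[3,2-b]pyran-2-yl]pent-4-en-2-yl benzoate | C[C@@H](OC(=O)c1ccccc1)[C@@H](O)/C=C/[C@@H]1O[C@@H]2C=CC(=O)O[C@@H]2[C@@H]1O | target

## Step count and least certain steps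

Total: 16 steps. Longest linear sequence: 12 steps (steps 1, 2, 5–13 and 16 from 1; the branch from 5 through steps 3 and 4 is equally long).

Step 9 (key step). Most likely to go wrong: the silver-assisted loss of iodide from 13 may be slow, because the carbon sits between two oxygen-bearing carbons, and the heat then needed invites addition of acetic acid to the ynoate or loss of the silyl ether. If the medium is too dry, 14 is opened by acetate to a trans diacetate; and if the iodonium ion forms reversibly on the crowded face, facial selectivity erodes. Fallback, setting out from 12 and returning at 15: the same two inversions are run with oxygen first and a sulfonate as leaving group. Peracid epoxidation (mCPBA, CH2Cl2) on the open face should give the 5,6-epoxide with the oxirane trans to the C4 and C7 substituents F1. Opening with CsOAc in AcOH–DMF should give the trans hydroxy acetate (acetate on the substituent face, hydroxyl on the other) F2, whose regiochemistry is again immaterial. Tf2O and pyridine give the triflate F3. Warming F3 in wet AcOH with NaOAc lets the acetate carbonyl displace triflate with inversion, which forms 14 without silver or iodine and, after hydrolysis, 15.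

Step 5. Most likely to go wrong: wrong-sense or mismatched induction giving the 4,7-trans ether, attack at the unsubstituted allyl terminus (linear ether), or sluggish reaction of a hindered secondary alkoxide. Fallback, setting out from 4 and returning at 9: a palladium-catalysed dynamic kinetic asymmetric addition of 4 to racemic 2-vinyloxirane, using Pd2(dba)3, an enantiopure N,N'-(cyclohexane-1,2-diyl)bis[2-(diphenylphosphino)benzamide] and catalytic Et3B in CH2Cl2. This changes both the metal and the electrophile and should give (2R)-2-{[(3S)-5-(trimethylsilyl)pent-1-en-4-yn-3-yl]oxy}but-3-en-1-ol F4. Silylation of F4 (TBDPSCl, imidazole, DMF) gives 9.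

Step 8. Most likely to go wrong: proton transfer from C4 to acetylide or residual butyllithium, leading to the allenoate and then aromatisation to a furan, or to epimerisation at C4. Fallback, setting out from 11 and returning at 12: oxidative methoxycarbonylation of the terminal alkyne with PdCl2 (cat.), CuCl2 (2 equiv), NaOAc, CO (1 atm) in MeOH at rt. This carbonylates a palladium acetylide without any strong base and forms no new intermediate on the way.

Step 12, together with step 13. Most likely to go wrong: the unprotected β-hydroxy aldehyde may epimerise at C7 or decompose by retro-aldol or elimination pathways; the polar compounds 19 and 20 may be lost on handling; and the free C8 hydroxyl of 19 may add to C3 of the lactone before it is oxidised. Fallback, setting out from 19 and returning at 26: both hydroxyls are silylated (TESOTf, 2,6-lutidine, CH2Cl2, −78 °C) to the bis(triethylsilyl) ether F5. Swern conditions, known to oxidise primary triethylsilyl ethers directly, convert only the C8 ether into the O6-triethylsilyl aldehyde F6. Takai olefination gives the O6-triethylsilyl vinyl iodide F7, and coupling with 25 as in step 16 gives the O6-triethylsilyl ether of the target F8. HF·pyridine in THF–pyridine at 0 °C then frees 26 under conditions too mild and acidic for benzoate migration.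

Step 16. Most likely to go wrong: low facial discrimination at C10, since the aldehyde offers only methyl against hydrogen beside the benzoate; racemisation of 25 before it reacts; and shift of the benzoate to O10 in the chromium alkoxide. Fallback, setting out from 20 and 25 and returning at 26: the C10 centre is made on the small fragment, where isomers are cheap to separate. Addition of vinyl bromide to 25 (CrCl2, NiCl2 cat., DMSO) gives (2R,3S)-3-hydroxypent-4-en-2-yl benzoate F10, purified from its C10 epimer. Methylenation of 20 (CH2I2, Zn, TiCl4, THF, 0 °C) gives the C7-vinyl lactone F9. Cross-metathesis of F9 with excess F10, using the second-generation Hoveyda–Grubbs catalyst RuCl2(=CH-C6H4-2-OiPr)(H2IMes) in CH2Cl2 at 40 °C, should give 26 with the E alkene.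

## Further compounds

F1 | step 9 | methyl 3-[5-{[(tert-butyldiphenylsilyl)oxy]methyl}-3,4-epoxyoxolan-2-yl]prop-2-ynoate, oxirane trans to the C4 and C7 substituents | COC(=O)C#C[C@H]1O[C@@H](CO[Si](c2ccccc2)(c2ccccc2)C(C)(C)C)[C@@H]3O[C@H]13
F2 | step 9 | trans hydroxy acetate: C6 acetate on the substituent face, C5 hydroxyl on the opposite face | COC(=O)C#C[C@H]1O[C@@H](CO[Si](c2ccccc2)(c2ccccc2)C(C)(C)C)[C@@H](OC(C)=O)[C@@H]1O
F3 | step 9 | C5 trifluoromethanesulfonate of F2 | COC(=O)C#C[C@H]1O[C@@H](CO[Si](c2ccccc2)(c2ccccc2)C(C)(C)C)[C@@H](OC(C)=O)[C@@H]1OS(=O)(=O)C(F)(F)F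
F4 | step 5 | (2R)-2-{[(3S)-5-(trimethylsilyl)pent-1-en-4-yn-3-yl]oxy}but-3-en-1-ol | C=C[C@@H](C#C[Si](C)(C)C)O[C@H](C=C)CO
F0 | step 8 | none | none
F5 | step 12 | bis(triethylsilyl) ether of 19 | CC[Si](CC)(CC)OC[C@@H]1O[C@@H]2C=CC(=O)O[C@@H]2[C@@H]1O[Si](CC)(CC)CC
F6 | step 12 | O6-triethylsilyl ether of 20 | O=C[C@@H]1O[C@@H]2C=CC(=O)O[C@@H]2[C@@H]1O[Si](CC)(CC)CC
F7 | step 12 | O6-triethylsilyl ether of 21 | I/C=C/[C@@H]1O[C@@H]2C=CC(=O)O[C@@H]2[C@@H]1O[Si](CC)(CC)CC
F8 | step 12 | O6-triethylsilyl ether of 26 | C[C@@H](OC(=O)c1ccccc1)[C@@H](O)/C=C/[C@@H]1O[C@@H]2C=CC(=O)O[C@@H]2[C@@H]1O[Si](CC)(CC)CC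
F9 | step 16 | (2S,3R,3aR,7aR)-2-ethenyl-3-hydroxy-2,3,3a,7a-tetrahydro-5H-furo[3,2-b]pyran-5-one | C=C[C@@H]1O[C@@H]2C=CC(=O)O[C@@H]2[C@@H]1O
F10 | step 16 | (2R,3S)-3-hydroxypent-4-en-2-yl benzoate | C[C@@H](OC(=O)c1ccccc1)[C@@H](O)C=C
A1 | alternative 1 | endo,endo 7-oxabicyclo[2.2.1]hept-5-ene-2,3-diol, acrylate on the future O5, tert-butyldimethylsilyl ether on the future O6 | C=CC(=O)O[C@@H]1[C@H](O[Si](C)(C)C(C)(C)C)[C@@H]2C=C[C@H]1O2
A2 | alternative 1 | C7-vinyl furo[3,2-b]pyran-5-one, O6 tert-butyldimethylsilyl ether, all-cis | C=C[C@@H]1O[C@@H]2C=CC(=O)O[C@@H]2[C@@H]1O[Si](C)(C)C(C)(C)C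
A3 | alternative 2 | open-chain cis-4,5-epoxide with free C6 and C7 hydroxyls, C1 silyloxymethyl alkyne, O10 silyl ether and O11 benzoate | C[C@@H](OC(=O)c1ccccc1)[C@@H](O[Si](C)(C)C(C)(C)C)/C=C/[C@H](O)[C@@H](O)[C@H]1O[C@H]1C#CCO[Si](C)(C)C(C)(C)C
A4 | alternative 2 | all-cis tetrahydrofuran 5,6-diol with C4 alkynyl group and complete side chain | C[C@@H](OC(=O)c1ccccc1)[C@@H](O[Si](C)(C)C(C)(C)C)/C=C/[C@@H]1O[C@H](C#CCO[Si](C)(C)C(C)(C)C)[C@H](O)[C@@H]1O
A5 | alternative 3 | C5 furan-2-yl carbinol with C6/C7 acetonide and complete side chain | C[C@@H](OC(=O)c1ccccc1)[C@@H](O[Si](C)(C)C(C)(C)C)/C=C/[C@@H]1OC(C)(C)O[C@H]1[C@@H](O)c1ccco1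
A6 | alternative 3 | 6-hydroxy-2H-pyran-3(6H)-one with the lactol at C1 (major anomer) | C[C@@H](OC(=O)c1ccccc1)[C@@H](O[Si](C)(C)C(C)(C)C)/C=C/[C@@H]1OC(C)(C)O[C@H]1[C@H]2O[C@H](O)C=CC2=O
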